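Readings and results are simulated with constants of no real substance; the scatter is artificial.

Per cent of L per mol% of G was the unit I read your runs in when you asked for a quick number on J and hunched that more J would help.

| flask | L | J | G | D | remark |
|---|---|---|---|---|---|
| north-east | 0.35 M | 1.2 equiv | 0.5 mol% | 0.097 mol% | the very flask that is asked about, followed so far |
| south | 0.35 M | 1.2 equiv | 0.5 mol% | 0.19 mol% | run made earlier |
| flask | 0.35 M | 1.20 equiv | 0.5 mol% | 0.097 mol% |  |

- north-east (time / min: E / %): 2.00: 4; 4.00: 5; 5.00: 7; 8.00: 15; 10.0: 16
- south (time / min: E / %): 6.00: 15; 20.0: 28; 30.0: 32; 50.0: 38; 60.0: 41; 90.0: 46

(scatter of a reading: 2 percentage points)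

- "the catalyst" is G with its forms; D is a second catalyst
- what has left L counts as converted, also if it is not yet product
- no earlier run changes the charge of J; that part of a forecast is a guess

* apparent order in J when 10% of the L are converted (percent change of the rate of making E for one percent more J charged)
* factor on the rate of making E when 10% of the L are converted if J is charged twice over

I followed one G, and I took it that at each fork it either turned over an L or left the round. The last reading of the south run, E 46% on 0.5 mol% of G at 90.0 min, gave 92.0 turnovers per G charged. This turnover number, the L turned per G charged before G is lost, is a reading with a scatter of 2 percentage points on E, and I took E for the L turned and treated G as lost by 90.0 min.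

No run varied J, so the next step was my guess: J removes G, the odds of loss per turnover go as cJ/cL, and the rate of making E follows cL times the G still working. At 10% conversion each G charged in the north-east flask had made 20.0 turnovers, and carrying the number over from the south run, although D differs between the two, I reckoned 21.7% of G lost. On that guess, twice the J would remove 43.5% in the north-east flask, so I committed to a factor of 0.722 and an order of −0.278.

The forecast gave an order of 0.4 (0 to 1) and a factor of 1.3 (1 to 2.1), on this ground: “In a two-catalyst cycle with partial saturation, J's order is probably fractional”.

The north-east flask gave an order of −0.15 and a factor of 0.741, against my −0.278 and 0.722.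

    L + G → G + Q (k = 16.0 /M/min)
    J + D + Q → D + E (k = 6500 /M²/min)
    J + G → X (k = 0.140 /M/min)

At 0.150 h the north-east flask held L 82.1%, so the L gone came to 35.9 turnovers per G charged. Divided by my turnover number of 92.0, that reckoned 39.0% of G lost in the north-east flask, where X stood at 39.0%. In the south run, E 15% at 6.00 min counted as 30.0 turnovers per G charged, which on the same count put 32.6% of G lost.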